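**Plan**

- Retrosynthesis: the phenol O–CH2OMe bond is cut first, then the C2–C3 bond of the hepta-1,5-diene chain, between the alkene carbon that bears the benzene ring and the carbon that bears the tiglate oxygen. The aryl half goes back to an aryl methyl ketone enol triflate (C–OTf, then the aryl–acetyl C–C bond, then the phenol C–O bond of a commercial benzaldehyde). The other half goes back to a racemic 1-chloroalkyl tiglate (C–Cl and C–O bonds, from 4-methylpent-3-enal and tigloyl chloride).
- Forward: the benzene ring is bought, not built. Steps 1–4 make the enol triflate (Dakin oxidation, MOM protection, ortho-lithiation/acetylation, triflation). Steps 5–6 make the chloro ester. The chain is joined in step 7 and the phenol is freed in step 8.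
- Enabling feature: C3 carries the ester oxygen. It is therefore at the aldehyde oxidation level (aldehyde + acyl chloride gives the halide), its radical is stabilized by the oxygen lone pair, and the tiglate C=O can bind nickel. C2 is an sp2 carbon attached to the benzene ring, that is, the carbon of an enol triflate.
- Stereochemistry: the only stereocenter, C3 (S), is set in step 7 by a chiral nickel catalyst that funnels both enantiomers of the racemic chloride into one ester. The E geometry of the tiglate is bought with tigloyl chloride.

Key step: step 7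

Remark: the sense of induction of the bis(oxazoline) ligand in step 7 is not predicted here; both antipodes of the ligand are available, and the one that gives the S ester is used.

**Route**

Step 1
Reactants: 1 2,4-dimethoxy-3-methylbenzaldehyde
Product: 3 2,4-dimethoxy-3-methylphenol, via aryl formate 2 (not isolated)
Conditions: mCPBA, CH2Cl2, 0 °C to rt; aq. NaHCO3 wash; then K2CO3 (cat.), MeOH, rt
Reagents that add atoms: mCPBA, O=C(OO)c1cccc(Cl)c1
Why: Baeyer–Villiger (Dakin-type) oxidation, in which the electron-rich aryl group (methoxy groups ortho and para to the formyl carbon) migrates to oxygen and mild methanolysis of the aryl formate frees the phenol.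

Step 2
Reactants: 3 2,4-dimethoxy-3-methylphenol
Product: 5 1,3-dimethoxy-4-(methoxymethoxy)-2-methylbenzene, via sodium phenoxide 4 (not isolated)
Conditions: NaH, THF/DMF, 0 °C; then MOMCl, 0 °C to rt
Reagents that add atoms: chloromethyl methyl ether (MOMCl), COCCl
Why: Williamson-type O-alkylation of the phenoxide with the reactive α-chloro ether; the MOM acetal serves as phenol protection and as the director for step 3.

Step 3
Reactants: 5 1,3-dimethoxy-4-(methoxymethoxy)-2-methylbenzene
Product: 8 1-[3,5-dimethoxy-2-(methoxymethoxy)-4-methylphenyl]ethan-1-one, via aryllithium 6 (not isolated), via lithium hemiaminal adduct 7 (not isolated)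
Conditions: nBuLi, TMEDA, THF, −20 to 0 °C; then MeC(O)N(OMe)Me, −78 °C to rt; H2O
Reagents that add atoms: N-methoxy-N-methylacetamide, CC(=O)N(C)OC
Why: Directed ortho-metalation followed by Weinreb ketone synthesis: the OMOM group is a stronger director than OMe and has only one free ortho position, and the chelated tetrahedral adduct stops the acylation at the ketone.

Step 4
Reactants: 8 1-[3,5-dimethoxy-2-(methoxymethoxy)-4-methylphenyl]ethan-1-one
Product: 10 1-[3,5-dimethoxy-2-(methoxymethoxy)-4-methylphenyl]ethenyl trifluoromethanesulfonate, via potassium enolate 9 (not isolated)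
Conditions: KN(SiMe3)2, THF, −78 °C; then PhNTf2, −78 to 0 °C
Reagents that add atoms: N-phenylbis(trifluoromethanesulfonimide) (PhNTf2), O=S(=O)(N(c1ccccc1)S(=O)(=O)C(F)(F)F)C(F)(F)F
Why: Enolate O-sulfonylation (enol triflate synthesis): the acetyl methyl group is the only enolizable position and the potassium enolate is triflated on oxygen.

Step 5
Reactants: 11 4-methylpent-3-en-1-ol
Product: 12 4-methylpent-3-enal
Conditions: Dess–Martin periodinane, NaHCO3, CH2Cl2, 0 °C; careful concentration, used at once
Reagents that add atoms: none
Why: Dess–Martin oxidation under bicarbonate buffer is neutral and fast at 0 °C, which should keep the β,γ-double bond from moving into conjugation.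

Step 6
Reactants: 12 4-methylpent-3-enal; 13 (2E)-2-methylbut-2-enoyl chloride (tigloyl chloride)
Product: 14 rac-1-chloro-4-methylpent-3-en-1-yl (2E)-2-methylbut-2-enoate
Conditions: ZnCl2 (cat.), CH2Cl2, −20 to 0 °C
Reagents that add atoms: none
Why: Lewis-acid-catalysed addition of an acyl chloride across the aldehyde C=O (1-chloroalkyl ester synthesis) is fast at low temperature and loses no atoms; the new center is deliberately racemic and the E geometry of the tiglate is untouched.

Step 7
Reactants: 10 1-[3,5-dimethoxy-2-(methoxymethoxy)-4-methylphenyl]ethenyl trifluoromethanesulfonate (1.0 equiv); 14 rac-1-chloro-4-methylpent-3-en-1-yl (2E)-2-methylbut-2-enoate (1.5 equiv)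
Product: 15 (3S)-2-[3,5-dimethoxy-2-(methoxymethoxy)-4-methylphenyl]-6-methylhepta-1,5-dien-3-yl (2E)-2-methylbut-2-enoate
Conditions: NiCl2(dme) (10 mol %), one enantiomer of 2,2'-(cyclopropane-1,1-diyl)bis(3a,8a-dihydro-8H-indeno[1,2-d]oxazole) (12 mol %), Mn powder (3 equiv), NaI (0.5 equiv), DMA, 0 °C
Reagents that add atoms: none
Why: Proposed new method: zerovalent nickel bearing the chiral bis(oxazoline) inserts into the C(sp2)–OTf bond of 10, a monovalent nickel species takes the halogen (chloride, or iodide after exchange with NaI) from either enantiomer of 14 to give one planar α-acyloxyalkyl radical, and capture of this radical by the alkenylnickel followed by reductive elimination from trivalent nickel forms the C(sp2)–C(sp3) bond, with Mn returning nickel to the low-valent state. The closest known reaction types are the nickel/bis(oxazoline)-catalysed asymmetric reductive cross-coupling of alkenyl bromides with racemic benzylic chlorides (also α-chlorosilanes and N-hydroxyphthalimide esters) and the nickel-catalysed enantioconvergent couplings of racemic 1-haloalkyl esters with alkyl nucleophiles; the combination of an alkenyl electrophile with a 1-haloalkyl ester goes beyond them. No ring is closed. The only stereocenter (C3, S) is set by the ligand on nickel in the radical capture/reductive elimination, so that both enantiomers of 14 should converge on one product. The step needs cross- over homo-coupling, which the two different activation modes should secure (two-electron for the enol triflate, one-electron for the alkyl halide); it also needs a radical that spares the alkenes, which the α,β-disubstituted tiglate (only a 4-exo or 5-endo closure is open) and the reversibility of 3-exo attack on the prenyl alkene should secure. Ionization of the allylic ester product by zerovalent nickel should be held back by the low temperature and by the faster insertion into 10.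

Step 8
Reactants: 15 (3S)-2-[3,5-dimethoxy-2-(methoxymethoxy)-4-methylphenyl]-6-methylhepta-1,5-dien-3-yl (2E)-2-methylbut-2-enoate
Product: 16 (3S)-2-(2-hydroxy-3,5-dimethoxy-4-methylphenyl)-6-methylhepta-1,5-dien-3-yl (2E)-2-methylbut-2-enoate
Conditions: NaHSO4·SiO2, CH2Cl2, rt
Reagents that add atoms: none
Why: Acid-catalysed hydrolysis of the aryl methoxymethyl acetal on a weakly acidic solid support, a method selective for phenolic MOM ethers; the allylic ester, both alkenes and the stereocenter should not react under these conditions.

**Compound list**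

1 | 2,4-dimethoxy-3-methylbenzaldehyde | COc1ccc(C=O)c(OC)c1C | starting material
2 | 2,4-dimethoxy-3-methylphenyl formate | O=COc1ccc(OC)c(C)c1OC | intermediate (not isolated)
3 | 2,4-dimethoxy-3-methylphenol | Oc1ccc(OC)c(C)c1OC | intermediate
4 | sodium 2,4-dimethoxy-3-methylphenoxide | [Na+].[O-]c1ccc(OC)c(C)c1OC | intermediate (not isolated)
5 | 1,3-dimethoxy-4-(methoxymethoxy)-2-methylbenzene (MOM ether of 3) | COCOc1ccc(OC)c(C)c1OC | intermediate
6 | [3,5-dimethoxy-2-(methoxymethoxy)-4-methylphenyl]lithium | [Li]c1cc(OC)c(C)c(OC)c1OCOC | intermediate (not isolated)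
7 | lithium 1-[3,5-dimethoxy-2-(methoxymethoxy)-4-methylphenyl]-1-[methoxy(methyl)amino]ethan-1-olate | [Li]OC(C)(N(C)OC)c1cc(OC)c(C)c(OC)c1OCOC | intermediate (not isolated)
8 | 1-[3,5-dimethoxy-2-(methoxymethoxy)-4-methylphenyl]ethan-1-one | CC(=O)c1cc(OC)c(C)c(OC)c1OCOC | intermediate
9 | potassium 1-[3,5-dimethoxy-2-(methoxymethoxy)-4-methylphenyl]ethen-1-olate | [K+].[O-]C(=C)c1cc(OC)c(C)c(OC)c1OCOC | intermediate (not isolated)
10 | 1-[3,5-dimethoxy-2-(methoxymethoxy)-4-methylphenyl]ethenyl trifluoromethanesulfonate | C=C(OS(=O)(=O)C(F)(F)F)c1cc(OC)c(C)c(OC)c1OCOC | intermediate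
11 | 4-methylpent-3-en-1-ol | CC(C)=CCCO | starting material
12 | 4-methylpent-3-enal | CC(C)=CCC=O | intermediate
13 | (2E)-2-methylbut-2-enoyl chloride (tigloyl chloride) | O=C(Cl)/C(C)=C/C | starting material
14 | rac-1-chloro-4-methylpent-3-en-1-yl (2E)-2-methylbut-2-enoate | CC(C)=CCC(Cl)OC(=O)/C(C)=C/C | intermediate
15 | (3S)-2-[3,5-dimethoxy-2-(methoxymethoxy)-4-methylphenyl]-6-methylhepta-1,5-dien-3-yl (2E)-2-methylbut-2-enoate | C=C(c1cc(OC)c(C)c(OC)c1OCOC)[C@H](CC=C(C)C)OC(=O)/C(C)=C/C | intermediate
16 | (3S)-2-(2-hydroxy-3,5-dimethoxy-4-methylphenyl)-6-methylhepta-1,5-dien-3-yl (2E)-2-methylbut-2-enoate | C=C(c1cc(OC)c(C)c(OC)c1O)[C@H](CC=C(C)C)OC(=O)/C(C)=C/C | target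

**Count**

Total steps: 8. Longest linear sequence: 6 steps (1 → 3 → 5 → 8 → 10 → 15 → 16).

**Steps most likely to fail**

1. Step 7 (proposed new method). What may go wrong: slow or unselective capture of the α-acyloxyalkyl radical by the hindered 1-arylvinylnickel species, which would show as poor enantioselectivity, as reduction or dimerization of either partner, or as loss of HCl from 14; the allylic ester product may also be ionized by low-valent nickel. Fallback with known chemistry (lithiation–borylation), setting out from 10, 11 and 13 and coming back at 15: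
   - Enol triflate 10 is borylated (B2pin2, PdCl2(PPh3)2, PPh3, KOPh, toluene, 50 °C) to the alkenylboronic ester F1.
   - Alcohol 11 is carbamoylated (iPr2NCOCl, Et3N, CH2Cl2, reflux) to the carbamate F2.
   - F2 is deprotonated with sBuLi/(+)-sparteine (Et2O, −78 °C) to the configurationally stable lithiated carbamate F3.
   - F1 adds with retention to give the boronate complex F4; its 1,2-alkenyl shift (MgBr2·OEt2, warming) displaces the carbamate with inversion and gives the allylic boronic ester F5.
   - Oxidation in the same flask (NaOH, H2O2, THF, 0 °C) with retention should give the (S)-alcohol F6.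
   - F6 is acylated with 13 (pyridine, DMAP cat., CH2Cl2, 0 °C) to 15.

2. Step 6. What may go wrong: Lewis-acid-induced migration of the β,γ-double bond of 12 into conjugation, Prins-type self-condensation of the aldehyde, or loss of HCl from 14 to a dienyl ester during isolation. The fallback replaces the halide by a redox-active ester, so that neither the aldehyde nor a 1-haloalkyl ester is needed; it sets out from 13 and comes back at 15:
   - Commercial 2,2-dimethyl-1,3-dioxolan-4-one is alkylated (LiN(iPr)2, THF, −78 °C; prenyl bromide) to the dioxolanone F7.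
   - Hydrolysis (LiOH, THF/H2O; then acidification) gives the racemic hydroxy acid F8.
   - O-Acylation with 13 (pyridine, CH2Cl2, 0 °C; water work-up) gives the acyloxy acid F9.
   - N-Hydroxyphthalimide, N,N'-diisopropylcarbodiimide and DMAP (cat.) give the N-hydroxyphthalimide ester F10.
   - F10 is coupled with 10 under the nickel/bis(oxazoline)/Mn conditions of step 7. Loss of CO2 and phthalimide gives the same α-acyloxyalkyl radical, and the coupling should give 15.

3. Step 3. What may go wrong: lithiation at the wrong ring position (next to the 4-methoxy group), or proton transfer from the Weinreb amide to the aryllithium, which returns 5. The fallback uses chelation-controlled electrophilic ortho-formylation in place of metalation; it sets out from 3 and comes back at 8: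
   - Phenol 3 is formylated only ortho to the hydroxyl group (MgCl2, Et3N, paraformaldehyde, MeCN, reflux) to the salicylaldehyde F11.
   - Protection (MOMCl, iPr2NEt, CH2Cl2) gives the aldehyde F12.
   - MeMgBr (THF, 0 °C) gives the carbinol F13.
   - Dess–Martin oxidation (CH2Cl2, rt) gives 8.

**Further compounds**

F1 | step 7 | 2-{1-[3,5-dimethoxy-2-(methoxymethoxy)-4-methylphenyl]ethenyl}-4,4,5,5-tetramethyl-1,3,2-dioxaborolane | C=C(B1OC(C)(C)C(C)(C)O1)c1cc(OC)c(C)c(OC)c1OCOC
F2 | step 7 | 4-methylpent-3-en-1-yl N,N-diisopropylcarbamate | CC(C)=CCCOC(=O)N(C(C)C)C(C)C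
F3 | step 7 | (R)-1-lithio-4-methylpent-3-en-1-yl N,N-diisopropylcarbamate, (+)-sparteine complex | [Li][C@H](CC=C(C)C)OC(=O)N(C(C)C)C(C)C
F4 | step 7 | lithium boronate complex of F1 and F3 (R at carbon) | [Li+].C=C(c1cc(OC)c(C)c(OC)c1OCOC)[B-]1(OC(C)(C)C(C)(C)O1)[C@H](CC=C(C)C)OC(=O)N(C(C)C)C(C)C
F5 | step 7 | 2-{(3S)-2-[3,5-dimethoxy-2-(methoxymethoxy)-4-methylphenyl]-6-methylhepta-1,5-dien-3-yl}-4,4,5,5-tetramethyl-1,3,2-dioxaborolane | C=C(c1cc(OC)c(C)c(OC)c1OCOC)[C@H](CC=C(C)C)B1OC(C)(C)C(C)(C)O1
F6 | step 7 | (3S)-2-[3,5-dimethoxy-2-(methoxymethoxy)-4-methylphenyl]-6-methylhepta-1,5-dien-3-ol | C=C(c1cc(OC)c(C)c(OC)c1OCOC)[C@H](CC=C(C)C)O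
F7 | step 6 | rac-2,2-dimethyl-5-(3-methylbut-2-en-1-yl)-1,3-dioxolan-4-one | CC(C)=CCC1OC(C)(C)OC1=O
F8 | step 6 | rac-2-hydroxy-5-methylhex-4-enoic acid | CC(C)=CCC(O)C(=O)O
F9 | step 6 | rac-5-methyl-2-{[(2E)-2-methylbut-2-enoyl]oxy}hex-4-enoic acid | CC(C)=CCC(OC(=O)/C(C)=C/C)C(=O)O
F10 | step 6 | rac-1,3-dioxoisoindolin-2-yl 5-methyl-2-{[(2E)-2-methylbut-2-enoyl]oxy}hex-4-enoate | CC(C)=CCC(OC(=O)/C(C)=C/C)C(=O)ON1C(=O)c2ccccc2C1=O
F11 | step 3 | 2-hydroxy-3,5-dimethoxy-4-methylbenzaldehyde | O=Cc1cc(OC)c(C)c(OC)c1O
F12 | step 3 | 3,5-dimethoxy-2-(methoxymethoxy)-4-methylbenzaldehyde | O=Cc1cc(OC)c(C)c(OC)c1OCOC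
F13 | step 3 | rac-1-[3,5-dimethoxy-2-(methoxymethoxy)-4-methylphenyl]ethan-1-ol | CC(O)c1cc(OC)c(C)c(OC)c1OCOC
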